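The amount of target does not hold at its highest reading in the blue run: it reads 47.4% at 4.00 h and 42.0% at 6.00 h. That difference of 5.4 percentage points is larger than the scatter of 1 point.

| flask | starting material | temperature | remark | time |
|---|---|---|---|---|
| blue | 2.1 M | −5 °C | run made earlier |  |
| red | 2.1 M | 12 °C | run made earlier |  |
| epsilon | 1.5 M | 0 °C |  | 8.0 h |
| theta | 1.5 M |  | at 0 °C until 6.0 h, from then on at 25 °C | 8.0 h |
| zeta | 1.5 M | 25 °C |  | 8.0 h |

| blue: time / h | blue: target / % | red: time / h | red: target / % |
|---|---|---|---|
| 0.500 | 26.2 | 0.250 | 40.5 |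
| 0.833 | 33.9 | 0.500 | 46.6 |
| 1.33 | 42.3 | 0.667 | 50.5 |
| 2.00 | 45.9 | 1.00 | 56.8 |
| 3.00 | 46.9 | 1.50 | 59.3 |
| 4.00 | 47.4 | 2.00 | 61.5 |
| 6.00 | 42.0 | 3.00 | 60.5 |

(scatter of a reading: 1 percentage point)

1. the flask that comes out highest in amount of target, in percent of the starting material charged, or "all alike" when all lie within 1.5 percentage points (epsilon / theta / zeta / all alike)
2. target at the end, in percent of the starting material charged, epsilon
3. target at the end, in percent of the starting material charged, theta
4. target at the end, in percent of the starting material charged, zeta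

- a reading or a percentage of target counts all its forms, free or not

I read the blue peak as kinetic rather than thermodynamic control, and two times then count. From those two blue readings you get 16.5 h; this is the fade lifetime, the time in which target past its peak falls by a factor e. It rests on one blue step, and the last red step loses 1 point. The other time is the hold past the peak, 4.00 h if epsilon peaks when blue did. The rise drops out of the reckoning: blue stood at half of its peak by 0.500 h, far earlier than 8.0 h. The ratio of hold to fade is 0.242, so my own figure for epsilon, starting from the blue peak, is 37.2%.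

The forecast gives 51% for epsilon, 64% for theta and 68% for zeta, with zeta highest. Of the late blue reading it says “Red shows no decay, so I discount it”. Its epsilon figure is higher than mine.

The flasks give 26.6% in epsilon, 55.9% in theta and 50.3% in zeta, so theta is highest.

    starting material ⇌ target (K = 2.00, k = 0.523 min⁻¹, Ea = 78.0 kJ mol⁻¹, ΔH = 28.0 kJ mol⁻¹)
    target ⇌ isomer of the product (K = 1.91, k = 0.569 min⁻¹, Ea = 85.0 kJ mol⁻¹, ΔH = −22.0 kJ mol⁻¹)
    isomer of the product ⇌ starting material (k = 0.0663 min⁻¹, Ea = 96.0 kJ mol⁻¹)
    crystals ⇌ target, rate k4*(cs4 - [target]) while solid is left; crystals form when [target] > cs4 (solubility = 0.170 M, k = 0.194 min⁻¹)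
    starting material ⇌ dormant form (K = 3.80, k = 0.0120 min⁻¹, Ea = 100 kJ mol⁻¹, ΔH = −34.0 kJ mol⁻¹)
    2 starting material → homo dimer (k = 0.00776 M⁻¹ min⁻¹, Ea = 56.0 kJ mol⁻¹)
    (constants at 25 °C)

Now take the neighbouring flask, theta stopped at 3.0 h, while still at its first temperature. It holds 36.7% of target, 10 points under the blue reading at that time. Carried forward 5.00 h with 16.5 h, this amount becomes 27.1%, and epsilon, the same charge kept cold, reads 26.6%.

The numbers in the tables are simulated with made-up constants; the scatter is artificial.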